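**Retrosynthetic overview**
- The target comes from selective O-acetylation of the side-chain alcohol of 2-hydroxy-3-[(2S)-2-hydroxypropyl]-5,6,8-trimethoxy-1,4-naphthoquinone.
- Ring B is made in one flask in the order a polyketide pathway uses: Claisen chain extension (C1–C2 bond, from the C3 carbanion of 4,6,7-trimethoxyphthalide and (S)-γ-valerolactone, which supplies C2, C3, the side chain and the stereocenter), intramolecular Claisen (Dieckmann) closure of C3–C4 onto the phthalide carbonyl, then autoxidation of the naphthalene-1,2,4-triol.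
- 4,6,7-Trimethoxyphthalide comes from 2,4,5-trimethoxybenzaldehyde by ortho-lithiation/carboxylation at C6, reduction and lactonisation; this fixes which quinone carbonyl lies next to the 5,6-dimethoxy side.
- Ring order: ring A is bought intact; the phthalide lactone ring is temporary and is opened in the annulation; ring B is the only ring formed.

Assumption: the target is the (S)-acetate as drawn, and (S)-γ-valerolactone (≥98% ee) is bought as a chiral-pool material.

**Step 1**
Reactants: 1 2,4,5-trimethoxybenzaldehyde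
Product: 7 4,6,7-trimethoxy-2-benzofuran-1(3H)-one, via lithium amino alkoxide 2 (not isolated), via ortho-lithiated amino alkoxide 3 (not isolated), via lithium carboxylate 4 (not isolated), via 6-formyl-2,3,5-trimethoxybenzoic acid 5 (not isolated), via 6-(hydroxymethyl)-2,3,5-trimethoxybenzoic acid 6 (not isolated)
Conditions: Me2NCH2CH2NHMe, n-BuLi, THF, −20 °C, then 1; n-BuLi (3 equiv), −20 °C, 20 h; CO2, −78 °C → rt; aq. NaOH, NaBH4, 0 °C → rt; 3 M HCl, 40 °C (one pot)
Reagents that add atoms: carbon dioxide, O=C=O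
Why: Comins-type directed ortho-metalation, in which the aldehyde is masked as the α-amino alkoxide whose chelating diamine arm, helped by the C5 methoxy group, directs n-BuLi to C6 (the only free ortho position) rather than to C3, followed by standard carboxylation, unmasking, NaBH4 reduction and acid lactonisation; no stereocenter is kept.

**Step 2**
Reactants: 7 4,6,7-trimethoxy-2-benzofuran-1(3H)-one; 8 (S)-γ-valerolactone
Product: 12 2-hydroxy-3-[(2S)-2-hydroxypropyl]-5,6,8-trimethoxynaphthalene-1,4-dione, via lithiated phthalide 9 (not isolated), via 3-acylphthalide 10 (not isolated), via naphthalene-1,2,4-triol 11 (not isolated)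
Conditions: LiN(i-Pr)2 (1.1 equiv), THF, −78 °C; 8 (1.5 equiv), −78 → −30 °C; NaOMe (5 equiv), MeOH, argon, −30 → 50 °C; 1 M HCl to pH 6, air, rt; then pH 3
Reagents that add atoms: none
Why: Proposed new method: the phthalide C3 carbanion 9 (the nucleophile of Hauser–Kraus and Sammes phthalide annulations, which is known to add to a lactone carbonyl in its own self-condensation) is C-acylated by the unhindered lactone 8 in a Claisen condensation that opens the lactone and is held by enolisation of 10; under methoxide the distal α-methylene enolate of 10 then attacks the phthalide carbonyl through the oxygen-bridged adduct of the Hauser–Kraus annulation, a Dieckmann closure with ring expansion of the Gabriel–Colman type whose closest carbocyclic precedent is the alkoxide rearrangement of 3-alkylidene-isochroman-1,4-diones to 2-alkyl-3-hydroxy-1,4-naphthoquinones, and triol 11 autoxidises to the quinone like any hydroxyhydroquinone; the stereocenter comes unchanged from 8 because only the acyl–oxygen bond breaks and the carbinol carbon is γ to the ketone and cannot enolise.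

**Step 3**
Reactants: 12 2-hydroxy-3-[(2S)-2-hydroxypropyl]-5,6,8-trimethoxynaphthalene-1,4-dione
Product: 14 (2S)-1-(3-hydroxy-5,7,8-trimethoxy-1,4-dioxo-1,4-dihydronaphthalen-2-yl)propan-2-yl acetate, via diacetate 13 (not isolated)
Conditions: Ac2O (3 equiv), pyridine, DMAP (cat.), CH2Cl2, 0 °C → rt; then aq. NaHCO3, THF, rt, 30 min; 1 M HCl to pH 3
Reagents that add atoms: acetic anhydride, CC(=O)OC(C)=O
Why: DMAP-catalysed acetylation esterifies both hydroxyls, and the enol acetate of 13, a vinylogous mixed anhydride, is hydrolysed by bicarbonate while the secondary alkyl acetate survives; the stereocenter is untouched because its C–O bond is never broken.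

**Compound list**
1 | 2,4,5-trimethoxybenzaldehyde | COc1cc(OC)c(OC)cc1C=O | starting material
2 | lithium {[2-(dimethylamino)ethyl](methyl)amino}(2,4,5-trimethoxyphenyl)methanolate (racemic aminal carbon) | [Li+].[O-]C(N(C)CCN(C)C)c1cc(OC)c(OC)cc1OC | intermediate
3 | lithium {[2-(dimethylamino)ethyl](methyl)amino}(2-lithio-3,4,6-trimethoxyphenyl)methanolate | [Li+].[Li]c1c(OC)c(OC)cc(OC)c1C([O-])N(C)CCN(C)C | intermediate
4 | dilithium 2-({[2-(dimethylamino)ethyl](methyl)amino}(oxido)methyl)-3,5,6-trimethoxybenzoate | [Li+].[Li+].[O-]C(=O)c1c(OC)c(OC)cc(OC)c1C([O-])N(C)CCN(C)C | intermediate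
5 | 6-formyl-2,3,5-trimethoxybenzoic acid (ring tautomer: 3-hydroxy-4,6,7-trimethoxyphthalide) | O=Cc1c(OC)cc(OC)c(OC)c1C(=O)O | intermediate
6 | 6-(hydroxymethyl)-2,3,5-trimethoxybenzoic acid (present as its sodium salt) | OCc1c(OC)cc(OC)c(OC)c1C(=O)O | intermediate
7 | 4,6,7-trimethoxy-2-benzofuran-1(3H)-one (4,6,7-trimethoxyphthalide) | O=C1OCc2c(OC)cc(OC)c(OC)c12 | intermediate
8 | (5S)-5-methyloxolan-2-one, (S)-γ-valerolactone | C[C@H]1CCC(=O)O1 | starting material
9 | 3-lithio-4,6,7-trimethoxy-2-benzofuran-1(3H)-one | [Li+].O=C1O[CH-]c2c(OC)cc(OC)c(OC)c12 | intermediate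
10 | 3-[(4S)-4-hydroxypentanoyl]-4,6,7-trimethoxy-2-benzofuran-1(3H)-one (both C3 epimers, present as enolate) | C[C@H](O)CCC(=O)C1OC(=O)c2c(OC)c(OC)cc(OC)c12 | intermediate
11 | 3-[(2S)-2-hydroxypropyl]-5,6,8-trimethoxynaphthalene-1,2,4-triol | COc1cc(OC)c2c(O)c(O)c(C[C@H](C)O)c(O)c2c1OC | intermediate
12 | 2-hydroxy-3-[(2S)-2-hydroxypropyl]-5,6,8-trimethoxynaphthalene-1,4-dione | COc1cc(OC)c2c(c1OC)C(=O)C(C[C@H](C)O)=C(O)C2=O | intermediate
13 | (2S)-1-[3-(acetyloxy)-5,7,8-trimethoxy-1,4-dioxo-1,4-dihydronaphthalen-2-yl]propan-2-yl acetate | COc1cc(OC)c2c(c1OC)C(=O)C(C[C@H](C)OC(C)=O)=C(OC(C)=O)C2=O | intermediate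
14 | (2S)-1-(3-hydroxy-5,7,8-trimethoxy-1,4-dioxo-1,4-dihydronaphthalen-2-yl)propan-2-yl acetate (CNP0321270.1) | COc1cc(OC)c2c(c1OC)C(=O)C(C[C@H](C)OC(C)=O)=C(O)C2=O | target

**Totals**
Total step count: 3. Longest linear sequence: 3 steps (1 → 7 → 12 → 14; 8 enters in step 2).

**Steps most likely to fail, with fallbacks**

Step 2 is the riskiest. The C-acylation of the phthalide carbanion by a saturated lactone and the ring expansion have no direct precedent in this combination, and self-condensation of 9 or retro-Claisen cleavage of 10 could win. The fallback sets out from 7 and comes back at 12, and lowers the oxidation level of the nucleophilic carbon so that only ordinary toluate chemistry is needed. Hydrogenolysis of the activated benzylic C–O bond of 7 (H2, 10% Pd/C, AcOH, cat. HClO4, 60 °C) gives 2,3,5-trimethoxy-6-methylbenzoic acid F4. MeI/K2CO3 in DMF gives methyl 2,3,5-trimethoxy-6-methylbenzoate F5. Lateral lithiation with LiN(i-Pr)2 at −78 °C (the di-ortho-substituted ester does not self-condense) and C-acylation with 8 give methyl 2-[(5S)-5-hydroxy-2-oxohexyl]-3,5,6-trimethoxybenzoate F6. NaOMe/MeOH closes this by an ordinary Dieckmann condensation to 2-[(2S)-2-hydroxypropyl]-5,7,8-trimethoxynaphthalene-1,3-diol F7, and aeration of the alkaline solution oxidises C4 of F7 to give 12.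

Step 1 is next. Lithiation could go to C3, between two methoxy groups, instead of C6. The fallback sets out from 1 and comes back at 7, and replaces lithiation by chelation-controlled cyclopalladation, which can only reach C6. Reductive amination of 1 (Me2NH, NaBH(OAc)3, ClCH2CH2Cl) gives N,N-dimethyl-1-(2,4,5-trimethoxyphenyl)methanamine F1. Pd(OAc)2-catalysed, amine-directed ortho C–H methoxycarbonylation (CO 1 atm, MeOH, Cu(OAc)2, LiCl) gives methyl 2-[(dimethylamino)methyl]-3,5,6-trimethoxybenzoate F2. Ethyl chloroformate in refluxing toluene cleaves the benzylic C–N bond to methyl 2-(chloromethyl)-3,5,6-trimethoxybenzoate F3, which lactonises on continued heating to 7.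

Step 3 is the least risky. The enol and the alcohol may not be fully discriminated, or the side-chain acetate may be lost in the hydrolytic work-up. The fallback sets out from 12 and comes back at 14, and separates the two kinds of ester by class (aryl against alkyl). Reductive acetylation (Zn dust, Ac2O, pyridine, rt) gives the leuco tetraacetate (2S)-1-[1,3,4-tris(acetyloxy)-5,7,8-trimethoxynaphthalen-2-yl]propan-2-yl acetate F8. Pyrrolidine (3.3 equiv, CH2Cl2, 0 °C, argon) removes only the three aryl acetates to give (2S)-1-(1,3,4-trihydroxy-5,7,8-trimethoxynaphthalen-2-yl)propan-2-yl acetate F9, which air oxidises to 14.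

**Further compounds**
F1 | step 1 | N,N-dimethyl-1-(2,4,5-trimethoxyphenyl)methanamine | CN(C)Cc1cc(OC)c(OC)cc1OC
F2 | step 1 | methyl 2-[(dimethylamino)methyl]-3,5,6-trimethoxybenzoate | COC(=O)c1c(OC)c(OC)cc(OC)c1CN(C)C
F3 | step 1 | methyl 2-(chloromethyl)-3,5,6-trimethoxybenzoate | COC(=O)c1c(OC)c(OC)cc(OC)c1CCl
F4 | step 2 | 2,3,5-trimethoxy-6-methylbenzoic acid | Cc1c(OC)cc(OC)c(OC)c1C(=O)O
F5 | step 2 | methyl 2,3,5-trimethoxy-6-methylbenzoate | Cc1c(OC)cc(OC)c(OC)c1C(=O)OC
F6 | step 2 | methyl 2-[(5S)-5-hydroxy-2-oxohexyl]-3,5,6-trimethoxybenzoate | C[C@H](O)CCC(=O)Cc1c(OC)cc(OC)c(OC)c1C(=O)OC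
F7 | step 2 | 2-[(2S)-2-hydroxypropyl]-5,7,8-trimethoxynaphthalene-1,3-diol | COc1cc(OC)c2cc(O)c(C[C@H](C)O)c(O)c2c1OC
F8 | step 3 | (2S)-1-[1,3,4-tris(acetyloxy)-5,7,8-trimethoxynaphthalen-2-yl]propan-2-yl acetate | COc1cc(OC)c2c(OC(C)=O)c(OC(C)=O)c(C[C@H](C)OC(C)=O)c(OC(C)=O)c2c1OC
F9 | step 3 | (2S)-1-(1,3,4-trihydroxy-5,7,8-trimethoxynaphthalen-2-yl)propan-2-yl acetate | COc1cc(OC)c2c(O)c(O)c(C[C@H](C)OC(C)=O)c(O)c2c1OC
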